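**Plan**

1. Retrosynthesis: first the fourteen O–benzyl bonds and the lower gallate ester are cut; then, in one operation, C4–C4a and O1–C8a of the lower pyran ring (ring C), giving an aryl iodide and a γ-iodo alcohol; then the upper C4–lower C8 bond (Friedel–Crafts); the iodo alcohol is cut between its two carbinol carbons (alkoxyallylboration of an aldehyde).
2. Forward: rings A, C and B of the upper unit come intact from (−)-epicatechin; 5-iodoresorcinol dibenzyl ether is attached at upper C4 and becomes lower ring A with iodine on the future C8a; lower ring C is then annulated onto it with a three-carbon piece that already carries ring B; esterification and global hydrogenolysis finish.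
3. Enabling feature: in lower ring A, C8a lies between C8 (substituted by upper C4) and C4a (C–H), and O1 and C4 of lower ring C are the two ends of the chain O1–C2–C3–C4. An aryl iodide at C8a with one blocked and one free ortho position is the substrate of a palladium/norbornene (Catellani) relay, which can place an alkyl electrophile (C4) on the ortho carbon and a nucleophile (O1) on the ipso carbon.
4. Stereochemistry: upper C2/C3 from (−)-epicatechin; upper C4 (β) by attack anti to the participating 3-O-acyl group and the 2-aryl group; lower C2/C3 by reagent-controlled (Z)-γ-alkoxyallylboration, untouched by the annulation.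

Key step: step 10

Remark: flavan numbering is used for both units ("upper" = unit bonded through C4, "lower" = unit bonded through C8), and 3,3'- is read as the gallate at C3 of each unit.

**Route**

Step 1
Reactants: 1 (−)-epicatechin
Product: 2 5,7,3',4'-tetra-O-benzyl-(−)-epicatechin
Conditions: BnBr (4.4 equiv), K2CO3, DMF, 0 °C → rt
Reagents that add atoms: benzyl bromide, BrCc1ccccc1
Why: Williamson etherification; carbonate deprotonates only the four phenols, so the secondary 3-OH stays free and no stereocenter is touched.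

Step 2
Reactants: 2 5,7,3',4'-tetra-O-benzyl-(−)-epicatechin
Product: 3 (2R,3R,4S)-5,7-bis(benzyloxy)-2-[3,4-bis(benzyloxy)phenyl]-4-(2-ethoxyethoxy)chroman-3-ol (4β-ether)
Conditions: DDQ, 2-ethoxyethanol, CH2Cl2, rt
Reagents that add atoms: 2-ethoxyethanol, CCOCCO
Why: DDQ benzylic oxidation; hydride abstraction from C4 (activated by the 5,7-dialkoxy ring and O1) gives a quinone-methide-type cation that the alcohol should trap from the β face, anti to the 3-OH and the 2-aryl group (this center is ionised again in step 5).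

Step 3
Reactants: 3 the 4β-(2-ethoxyethoxy) alcohol; 4 3,4,5-tris(benzyloxy)benzoic acid
Product: 5 (2R,3R,4S)-5,7-bis(benzyloxy)-2-[3,4-bis(benzyloxy)phenyl]-4-(2-ethoxyethoxy)chroman-3-yl 3,4,5-tris(benzyloxy)benzoate
Conditions: DCC, DMAP (cat.), CH2Cl2, rt
Reagents that add atoms: none
Why: Steglich esterification of the secondary 3-OH under neutral conditions that leave the acid-labile C4 ether intact.

Step 4
Reactants: 6 5-iodoresorcinol
Product: 7 1,3-bis(benzyloxy)-5-iodobenzene
Conditions: BnBr, K2CO3, acetone, reflux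
Reagents that add atoms: benzyl bromide, BrCc1ccccc1
Why: Williamson etherification of both phenols.

Step 5
Reactants: 5 the galloylated C4 electrophile; 7 1,3-bis(benzyloxy)-5-iodobenzene (6 equiv)
Product: 8 (2R,3R,4R)-5,7-bis(benzyloxy)-2-[3,4-bis(benzyloxy)phenyl]-4-[2,4-bis(benzyloxy)-6-iodophenyl]chroman-3-yl 3,4,5-tris(benzyloxy)benzoate (aryl group 4β)
Conditions: TMSOTf (0.2 equiv), CH2Cl2, −78 → −30 °C, slow addition of 5; Et3N quench
Reagents that add atoms: none
Why: Friedel–Crafts alkylation; TMSOTf ionises the C4 ether to a cation bridged by the 3-O-acyl group, and the arene, reacting through the carbon ortho to iodine and para to a benzyloxy group (the carbon between the two ethers is doubly flanked), should open it anti to C3–O and the 2-aryl group, which sets upper C4 as β (4R).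

Step 6
Reactants: 9 allyl alcohol
Product: 10 3-(methoxymethoxy)prop-1-ene
Conditions: MOMCl, iPr2NEt, CH2Cl2, 0 °C → rt
Reagents that add atoms: chloromethyl methyl ether, COCCl
Why: O-alkylation of the alcohol by the reactive α-chloro ether under amine base (methoxymethyl ether formation).

Step 7
Reactants: 10 3-(methoxymethoxy)prop-1-ene; 11 3,4-bis(benzyloxy)benzaldehyde
Product: 16 (1R,2R)-1-[3,4-bis(benzyloxy)phenyl]-2-(methoxymethoxy)but-3-en-1-ol, via (Z)-alkoxyallyllithium 12 (not isolated), via borate complex 13 (not isolated), via (Z)-alkoxyallylborane 14 (not isolated), via borinate 15 (not isolated)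
Conditions: sBuLi, THF, −78 °C; (−)-Ipc2BOMe [from (+)-α-pinene]; BF3·OEt2; 11, −78 °C → rt; NaOH, H2O2
Reagents that add atoms: none
Why: Brown-type alkoxyallylboration; the chelated (Z)-alkoxyallyl anion is passed to boron with its geometry, the chair Zimmerman–Traxler transition state turns Z into the syn (threo) relation of C1–OH and C2–OMOM, and the isopinocampheyl groups from (+)-α-pinene should select the aldehyde si face, giving (1R,2R).

Step 8
Reactants: 16 the homoallylic alcohol
Product: 18 (1R,2R)-1-[3,4-bis(benzyloxy)phenyl]-2-(methoxymethoxy)propane-1,3-diol, via ozonide 17 (not isolated)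
Conditions: O3, CH2Cl2, −78 °C; then NaBH4, MeOH, −78 → 0 °C
Reagents that add atoms: ozone, [O-][O+]=O
Why: Ozonolysis with reductive work-up; the terminal alkene is the most ozonophilic site, and direct hydride reduction of the ozonide keeps the epimerisable, retro-aldol-prone α-alkoxy-β-hydroxy aldehyde from accumulating, so C1 and C2 are preserved.

Step 9
Reactants: 18 the 1,3-diol
Product: 19 (1R,2S)-1-[3,4-bis(benzyloxy)phenyl]-3-iodo-2-(methoxymethoxy)propan-1-ol
Conditions: I2, PPh3, imidazole, CH2Cl2, 0 °C
Reagents that add atoms: iodine, II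
Why: Garegg–Samuelsson iodination; the iodophosphonium activates the unhindered primary hydroxyl much faster than the secondary benzylic one and iodide displaces it by SN2 at the primary carbon, so no stereocenter is involved (the descriptor at C2 changes only by priority).

Step 10
Reactants: 8 the aryl iodide; 19 the γ-iodo alcohol (2 equiv)
Product: 20 3-O-[3,4,5-tris(benzyloxy)benzoyl]-5,7,3',4'-tetra-O-benzylepicatechin-(4β→8)-5,7,3',4'-tetra-O-benzyl-3-O-(methoxymethyl)epicatechin
Conditions: Pd(OAc)2 (10 mol %), 2-dicyclohexylphosphino-2',6'-diisopropoxybiphenyl (20 mol %), norbornene (2 equiv), Cs2CO3 (3 equiv), 1,4-dioxane, 100 °C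
Reagents that add atoms: none
Why: Proposed new method: a Catellani-type annulation is proposed in which zerovalent palladium inserts into the C8a–I bond of 8, norbornene carbopalladation and carbonate-assisted palladation of C4a–H (the only free ortho position, its C–H acidified by the flanking C5 benzyloxy group) give the aryl–norbornyl palladacycle of divalent palladium, this takes up the primary iodide of 19 by SN2-type oxidative addition, reductive elimination from tetravalent palladium makes C4–C4a, norbornene leaves by β-carbon elimination and the aryl palladium alkoxide then makes O1–C8a by reductive elimination. The closest known reaction types are the palladium/norbornene annulations of ortho-substituted aryl iodides with bromoalkylamines (ortho alkylation, then ipso C–N closure to tetrahydroquinolines) and with epoxides (ortho alkylation, then ipso C–O closure to 2,3-dihydrobenzofurans), together with the palladium-catalysed cyclisation of aryl halides carrying a secondary alcohol to chromans; a γ-iodo alcohol has not been shown as the partner. Lower ring C closes in a [3+3] sense: the C–C bond forms first and intermolecularly, and the six-membered ring is then closed by C(aryl)–O reductive elimination from a seven-membered oxapalladacycle. No stereocenter is formed, and because neither the C2–O nor the C3–O bond of 19 is broken the lower C2 and C3 keep the (2R,3R) arrangement set in step 7. The step needs site selectivity, secured by the upper flavan at C8, which blocks the second ortho position, enforces norbornene extrusion after a single alkylation and, through the position of iodine, fixes the 4→8 connectivity, and it needs C–O reductive elimination to outrun β-hydride elimination of the benzylic alkoxide, for which the bulky dialkylbiaryl phosphine is chosen. The methoxymethyl group keeps O3 from closing a five-membered ring or migrating, and the upper ester should be spared because carbonate is the only base.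

Step 11
Reactants: 20 the methoxymethyl-protected dimer
Product: 22 3-O-[3,4,5-tris(benzyloxy)benzoyl]-5,7,3',4'-tetra-O-benzylepicatechin-(4β→8)-5,7,3',4'-tetra-O-benzylepicatechin (lower 3-OH free), via bipyridinium salt 21 (not isolated)
Conditions: TMSOTf, 2,2'-bipyridyl, CH2Cl2, 0 °C → rt; then H2O
Reagents that add atoms: none
Why: Methoxymethyl ether cleavage through the N-(alkoxymethyl)bipyridinium salt, which water hydrolyses; the silyl triflate is buffered by the pyridine base, so no free acid should reach the interflavan bond, the benzyl ethers or the ester.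

Step 12
Reactants: 22 the lower 3-alcohol; 4 3,4,5-tris(benzyloxy)benzoic acid
Product: 23 3,3'-bis-O-[3,4,5-tris(benzyloxy)benzoyl]-octa-O-benzylprocyanidin B2
Conditions: DCC, DMAP, CH2Cl2, rt
Reagents that add atoms: none
Why: Steglich esterification of the lower 3-OH, the only free hydroxyl left.

Step 13
Reactants: 23 the perbenzylated digallate
Product: 24 3,3'-di-O-galloylprocyanidin B2
Conditions: H2 (1 atm), Pd(OH)2/C, THF/MeOH/H2O, rt
Reagents that add atoms: none
Why: Hydrogenolysis of the fourteen benzyl C–O bonds at room temperature, conditions under which the benzoate esters, the C2–O1 bonds and the interflavan bond should not be cleaved.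

**Compound list**

1 | (−)-epicatechin | O[C@@H]1Cc2c(O)cc(O)cc2O[C@@H]1c1ccc(O)c(O)c1 | starting material
2 | 5,7,3',4'-tetra-O-benzyl-(−)-epicatechin | O[C@@H]1Cc2c(OCc3ccccc3)cc(OCc3ccccc3)cc2O[C@@H]1c1ccc(OCc2ccccc2)c(OCc2ccccc2)c1 | intermediate
3 | (2R,3R,4S)-5,7-bis(benzyloxy)-2-[3,4-bis(benzyloxy)phenyl]-4-(2-ethoxyethoxy)chroman-3-ol | O[C@@H]1[C@@H](OCCOCC)c2c(OCc3ccccc3)cc(OCc3ccccc3)cc2O[C@@H]1c1ccc(OCc2ccccc2)c(OCc2ccccc2)c1 | intermediate
4 | 3,4,5-tris(benzyloxy)benzoic acid | OC(=O)c1cc(OCc2ccccc2)c(OCc2ccccc2)c(OCc2ccccc2)c1 | starting material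
5 | 3-O-[3,4,5-tris(benzyloxy)benzoyl] ester of 3 | O=C(O[C@@H]1[C@@H](OCCOCC)c2c(OCc3ccccc3)cc(OCc3ccccc3)cc2O[C@@H]1c1ccc(OCc2ccccc2)c(OCc2ccccc2)c1)c1cc(OCc2ccccc2)c(OCc2ccccc2)c(OCc2ccccc2)c1 | intermediate
6 | 5-iodoresorcinol | Oc1cc(O)cc(I)c1 | starting material
7 | 1,3-bis(benzyloxy)-5-iodobenzene | Ic1cc(OCc2ccccc2)cc(OCc2ccccc2)c1 | intermediate
8 | (2R,3R,4R)-4-[2,4-bis(benzyloxy)-6-iodophenyl]-5,7-bis(benzyloxy)-2-[3,4-bis(benzyloxy)phenyl]chroman-3-yl 3,4,5-tris(benzyloxy)benzoate | O=C(O[C@@H]1[C@@H](c2c(OCc3ccccc3)cc(OCc3ccccc3)cc2I)c2c(OCc3ccccc3)cc(OCc3ccccc3)cc2O[C@@H]1c1ccc(OCc2ccccc2)c(OCc2ccccc2)c1)c1cc(OCc2ccccc2)c(OCc2ccccc2)c(OCc2ccccc2)c1 | intermediate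
9 | allyl alcohol | C=CCO | starting material
10 | 3-(methoxymethoxy)prop-1-ene | C=CCOCOC | intermediate
11 | 3,4-bis(benzyloxy)benzaldehyde | O=Cc1ccc(OCc2ccccc2)c(OCc2ccccc2)c1 | starting material
12 | (Z)-3-(methoxymethoxy)allyllithium | [Li]C/C=C\OCOC | intermediate
13 | lithium [(Z)-3-(methoxymethoxy)allyl](methoxy)bis(isopinocampheyl)borate | [Li+].CO[B-](C/C=C\OCOC)([C@@H]1C[C@@H]2C[C@H]([C@H]1C)C2(C)C)[C@@H]1C[C@@H]2C[C@H]([C@H]1C)C2(C)C | intermediate
14 | [(Z)-3-(methoxymethoxy)allyl]bis(isopinocampheyl)borane | COCO/C=C\CB([C@@H]1C[C@@H]2C[C@H]([C@H]1C)C2(C)C)[C@@H]1C[C@@H]2C[C@H]([C@H]1C)C2(C)C | intermediate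
15 | bis(isopinocampheyl)borinic ester of 16 | B(O[C@H](c1ccc(OCc2ccccc2)c(OCc2ccccc2)c1)[C@H](OCOC)C=C)([C@@H]1C[C@@H]2C[C@H]([C@H]1C)C2(C)C)[C@@H]1C[C@@H]2C[C@H]([C@H]1C)C2(C)C | intermediate
16 | (1R,2R)-1-[3,4-bis(benzyloxy)phenyl]-2-(methoxymethoxy)but-3-en-1-ol | O[C@H](c1ccc(OCc2ccccc2)c(OCc2ccccc2)c1)[C@H](OCOC)C=C | intermediate
17 | ozonide (1,2,4-trioxolane) of 16, mixture at the acetal carbon | O[C@H](c1ccc(OCc2ccccc2)c(OCc2ccccc2)c1)[C@H](OCOC)C1OCOO1 | intermediate
18 | (1R,2R)-1-[3,4-bis(benzyloxy)phenyl]-2-(methoxymethoxy)propane-1,3-diol | O[C@H](c1ccc(OCc2ccccc2)c(OCc2ccccc2)c1)[C@H](OCOC)CO | intermediate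
19 | (1R,2S)-1-[3,4-bis(benzyloxy)phenyl]-3-iodo-2-(methoxymethoxy)propan-1-ol | O[C@H](c1ccc(OCc2ccccc2)c(OCc2ccccc2)c1)[C@H](OCOC)CI | intermediate
20 | upper 3-O-[tris(benzyloxy)benzoyl], lower 3-O-methoxymethyl octa-O-benzylprocyanidin B2 | O=C(O[C@@H]1[C@@H](c2c(OCc3ccccc3)cc(OCc3ccccc3)c3c2O[C@H](c2ccc(OCc4ccccc4)c(OCc4ccccc4)c2)[C@H](OCOC)C3)c2c(OCc3ccccc3)cc(OCc3ccccc3)cc2O[C@@H]1c1ccc(OCc2ccccc2)c(OCc2ccccc2)c1)c1cc(OCc2ccccc2)c(OCc2ccccc2)c(OCc2ccccc2)c1 | intermediate
21 | N-(alkoxymethyl)-2,2'-bipyridinium triflate of the lower 3-oxygen | O=C(O[C@@H]1[C@@H](c2c(OCc3ccccc3)cc(OCc3ccccc3)c3c2O[C@H](c2ccc(OCc4ccccc4)c(OCc4ccccc4)c2)[C@H](OC[n+]2ccccc2-c2ccccn2)C3)c2c(OCc3ccccc3)cc(OCc3ccccc3)cc2O[C@@H]1c1ccc(OCc2ccccc2)c(OCc2ccccc2)c1)c1cc(OCc2ccccc2)c(OCc2ccccc2)c(OCc2ccccc2)c1.[O-]S(=O)(=O)C(F)(F)F | intermediate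
22 | upper 3-O-[tris(benzyloxy)benzoyl] octa-O-benzylprocyanidin B2 (lower 3-OH free) | O=C(O[C@@H]1[C@@H](c2c(OCc3ccccc3)cc(OCc3ccccc3)c3c2O[C@H](c2ccc(OCc4ccccc4)c(OCc4ccccc4)c2)[C@H](O)C3)c2c(OCc3ccccc3)cc(OCc3ccccc3)cc2O[C@@H]1c1ccc(OCc2ccccc2)c(OCc2ccccc2)c1)c1cc(OCc2ccccc2)c(OCc2ccccc2)c(OCc2ccccc2)c1 | intermediate
23 | 3,3'-bis-O-[3,4,5-tris(benzyloxy)benzoyl]-octa-O-benzylprocyanidin B2 | O=C(O[C@@H]1[C@@H](c2c(OCc3ccccc3)cc(OCc3ccccc3)c3c2O[C@H](c2ccc(OCc4ccccc4)c(OCc4ccccc4)c2)[C@H](OC(=O)c2cc(OCc4ccccc4)c(OCc4ccccc4)c(OCc4ccccc4)c2)C3)c2c(OCc3ccccc3)cc(OCc3ccccc3)cc2O[C@@H]1c1ccc(OCc2ccccc2)c(OCc2ccccc2)c1)c1cc(OCc2ccccc2)c(OCc2ccccc2)c(OCc2ccccc2)c1 | intermediate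
24 | 3,3'-di-O-galloylprocyanidin B2 | O=C(O[C@@H]1[C@@H](c2c(O)cc(O)c3c2O[C@H](c2ccc(O)c(O)c2)[C@H](OC(=O)c2cc(O)c(O)c(O)c2)C3)c2c(O)cc(O)cc2O[C@@H]1c1ccc(O)c(O)c1)c1cc(O)c(O)c(O)c1 | target

**Count and risks**

Total steps: 13. Longest linear sequence: 8 steps (1, 2, 3, 5, 10, 11, 12, 13).

Steps most likely to fail:

1. Step 10 (proposed new method). Palladation of C4a–H next to the C5 benzyloxy group may be too slow, so that the aryl palladium species is consumed by protodeiodination or by direct ipso reactions. The palladium alkoxide may undergo β-hydride elimination (ketone formation, or epimerisation of lower C2) before C–O reductive elimination. The iodo alcohol may cyclise to an oxetane under the base. Fallback with known chemistry: the lower unit is taken intact from the chiral pool. Slow addition of 5 to an excess of 2 (4 equiv) and TMSOTf in CH2Cl2 at −78 °C, the established Lewis-acid coupling of a C4 electrophile with C8 of a benzylated flavan-3-ol, should give 22 directly. The fallback sets out from 5 and 2 and comes back at 22; it makes no compound outside the list (F0), at the price of the oligomer and 4→6 regioisomer problems that the annulation avoids.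

2. Step 5. The iodoarene is a weaker nucleophile than ring A of the electrophile and of the product, so self-condensation and over-alkylation to oligomers may compete. Attack at the carbon between the two ethers may also erode regioselectivity. Fallback: the fallback sets out from 5 and 6. Free 5-iodoresorcinol 6, a much stronger nucleophile, is C-alkylated by 5 (TMSOTf, CH2Cl2/MeCN, −40 °C) at the carbon ortho to iodine and ortho/para to the hydroxyls. This should give (2R,3R,4R)-5,7-bis(benzyloxy)-2-[3,4-bis(benzyloxy)phenyl]-4-(2,4-dihydroxy-6-iodophenyl)chroman-3-yl 3,4,5-tris(benzyloxy)benzoate F1. Benzylation of its two phenols (BnBr, K2CO3, DMF) comes back to the route at 8.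

3. Step 9. The phosphonium reagent may also activate the electron-rich benzylic carbinol (ionisation, iodide substitution with loss of configuration at C1) or bring about cyclodehydration to an oxetane. Fallback: the fallback sets out from 18. Selective sulfonylation of the primary hydroxyl (TsCl, pyridine, 0 °C) should give (2R,3R)-3-[3,4-bis(benzyloxy)phenyl]-3-hydroxy-2-(methoxymethoxy)propyl 4-methylbenzenesulfonate F2. Finkelstein displacement (NaI, acetone, reflux) comes back to the route at 19.

**Further compounds**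

F0 | step 10 | none | none
F1 | step 5 | (2R,3R,4R)-5,7-bis(benzyloxy)-2-[3,4-bis(benzyloxy)phenyl]-4-(2,4-dihydroxy-6-iodophenyl)chroman-3-yl 3,4,5-tris(benzyloxy)benzoate | O=C(O[C@@H]1[C@@H](c2c(O)cc(O)cc2I)c2c(OCc3ccccc3)cc(OCc3ccccc3)cc2O[C@@H]1c1ccc(OCc2ccccc2)c(OCc2ccccc2)c1)c1cc(OCc2ccccc2)c(OCc2ccccc2)c(OCc2ccccc2)c1
F2 | step 9 | (2R,3R)-3-[3,4-bis(benzyloxy)phenyl]-3-hydroxy-2-(methoxymethoxy)propyl 4-methylbenzenesulfonate | O[C@H](c1ccc(OCc2ccccc2)c(OCc2ccccc2)c1)[C@H](OCOC)COS(=O)(=O)c1ccc(C)cc1
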